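## Retrosynthetic overview

1. The only non-aromatic ring, the tetrahydrofuran, is cut last at C7–O. The precursor is an acyclic 1,4-diol whose ring A is a free para-alkylphenol. Forward, dehydrogenation of that phenol gives a p-quinone methide that the C9' hydroxyl captures (5-exo), the ring-closing event of lignan biosynthesis, here run on the fully assembled trimer.
2. The threo 8''–O–4' guaiacylglycerol unit comes from an Evans syn-aldol of a ring B aryloxyacetyl imide with O-silyl vanillin. One LiBH4 reduction then releases the auxiliary and opens the lactone to the 1,4-diol.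
3. The trans-dibenzylbutyrolactone with differentiated phenols comes from a cyclopropane-fused lactone ((R)-epichlorohydrin plus diethyl malonate), a ring B aryl Grignard reagent and a ring A benzyl chloride.
4. Ring order: cyclopropane and lactone first (both sacrificed), tetrahydrofuran last.

Assumption: lignan numbering is used (ring A/C7–C9 = guaiacyl unit that ends on the tetrahydrofuran, ring B/C7'–C9' = central etherified unit, ring C/C7''–C9'' = guaiacylglycerol unit); 1, 2, 5, 7, 13, 14 and 18 are bought; TBS = tert-butyldimethylsilyl, Bn = benzyl.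

## Route

Step 1
Reactants: 1 diethyl malonate; 2 (R)-epichlorohydrin
Product: 4 ethyl (1S,5R)-2-oxo-3-oxabicyclo[3.1.0]hexane-1-carboxylate, via epoxy malonate 3 (not isolated)
Conditions: NaOEt (1.0 equiv), EtOH, 0 °C to 78 °C
Reagents that add atoms: none
Why: Tandem epoxide opening, Payne-type epoxide relocation, 3-exo-tet cyclopropanation and lactonization; the malonate carbanion attacks the original stereocentre of 2 with inversion, which fixes C5 as R (the future C8').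

Step 2
Reactants: 5 4-bromo-2-methoxyphenol
Product: 6 (4-bromo-2-methoxyphenoxy)(tert-butyl)dimethylsilane
Conditions: TBSCl, imidazole, DMF, rt
Reagents that add atoms: tert-butyldimethylsilyl chloride (TBSCl), CC(C)(C)[Si](C)(C)Cl
Why: Imidazole-promoted phenol silylation (Corey protocol) gives an aryl bromide that tolerates Grignard formation and whose phenol can later be freed by mild base alone.

Step 3
Reactants: 4 ethyl (1S,5R)-2-oxo-3-oxabicyclo[3.1.0]hexane-1-carboxylate; 6 (4-bromo-2-methoxyphenoxy)(tert-butyl)dimethylsilane; 7 4-(benzyloxy)-3-methoxybenzyl chloride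
Product: 10 ethyl (3R,4R)-3-[4-(benzyloxy)-3-methoxybenzyl]-4-[4-(tert-butyldimethylsilyloxy)-3-methoxybenzyl]-2-oxotetrahydrofuran-3-carboxylate, via arylmagnesium bromide 8 (not isolated), via bromomagnesium enolate 9 (not isolated)
Conditions: Mg, THF, 50 °C; then CuI (15 mol%), 4, THF, −40 to 0 °C; then 7, NaI (20 mol%), DMPU, 0 to 45 °C
Reagents that add atoms: none
Why: Copper-catalysed homoconjugate (SN2-type) addition of the aryl Grignard reagent opens the doubly activated cyclopropane at its CH2 without touching C5, and the malonate-type enolate is then benzylated in the same flask (tandem addition–enolate alkylation) anti to the C4 substituent; the quaternary C3 configuration is inconsequential.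

Step 4
Reactants: 10 ethyl (3R,4R)-3-[4-(benzyloxy)-3-methoxybenzyl]-4-[4-(tert-butyldimethylsilyloxy)-3-methoxybenzyl]-2-oxotetrahydrofuran-3-carboxylate
Product: 12 (3R,4R)-3-[4-(benzyloxy)-3-methoxybenzyl]-4-(4-hydroxy-3-methoxybenzyl)dihydrofuran-2(3H)-one, via trans-lactone silyl ether 11 (not isolated)
Conditions: LiCl, DMSO/H2O, 150 °C; then K2CO3 (20 mol%), MeOH, 40 °C
Reagents that add atoms: none
Why: Krapcho dealkoxycarbonylation followed by protonation and base equilibration of the lactone α-carbon gives the thermodynamic trans-3,4-dibenzyl lactone (C8 = R), and carbonate/methanol cleaves only the phenolic silyl ether, so ring B alone carries a free phenol.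

Step 5
Reactants: 13 (S)-4-benzyloxazolidin-2-one; 14 bromoacetyl bromide
Product: 16 (S)-4-benzyl-3-(2-bromoacetyl)oxazolidin-2-one, via N-lithio oxazolidinone 15 (not isolated)
Conditions: n-BuLi, THF, −78 °C; then 14, −78 to 0 °C
Reagents that add atoms: none
Why: N-Acylation of the lithiated Evans auxiliary occurs at the acyl bromide, which is far more electrophilic than the alkyl bromide.

Step 6
Reactants: 12 (3R,4R)-3-[4-(benzyloxy)-3-methoxybenzyl]-4-(4-hydroxy-3-methoxybenzyl)dihydrofuran-2(3H)-one; 16 (S)-4-benzyl-3-(2-bromoacetyl)oxazolidin-2-one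
Product: 17 (S)-4-benzyl-3-{2-[4-({(3R,4R)-4-[4-(benzyloxy)-3-methoxybenzyl]-5-oxotetrahydrofuran-3-yl}methyl)-2-methoxyphenoxy]acetyl}oxazolidin-2-one
Conditions: K2CO3, MeCN, rt
Reagents that add atoms: none
Why: Williamson ether synthesis in which the single free phenol (ring B) displaces the activated α-bromide under carbonate conditions that leave lactone, imide and the already thermodynamic C8 centre unchanged.

Step 7
Reactants: 18 vanillin
Product: 19 4-(tert-butyldimethylsilyloxy)-3-methoxybenzaldehyde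
Conditions: TBSCl, imidazole, DMF, rt
Reagents that add atoms: tert-butyldimethylsilyl chloride (TBSCl), CC(C)(C)[Si](C)(C)Cl
Why: Phenol silylation gives a ring C aldehyde whose protecting group survives boron aldol, hydride, hydrogenolysis and DDQ, and keeps ring C from forming a quinone methide in step 11.

Step 8
Reactants: 17 (S)-4-benzyl-3-{2-[4-({(3R,4R)-4-[4-(benzyloxy)-3-methoxybenzyl]-5-oxotetrahydrofuran-3-yl}methyl)-2-methoxyphenoxy]acetyl}oxazolidin-2-one; 19 4-(tert-butyldimethylsilyloxy)-3-methoxybenzaldehyde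
Product: 21 (S)-4-benzyl-3-{(2S,3R)-2-[4-({(3R,4R)-4-[4-(benzyloxy)-3-methoxybenzyl]-5-oxotetrahydrofuran-3-yl}methyl)-2-methoxyphenoxy]-3-[4-(tert-butyldimethylsilyloxy)-3-methoxyphenyl]-3-hydroxypropanoyl}oxazolidin-2-one, via dibutylboron enolate 20 (not isolated)
Conditions: Bu2BOTf (1.2 equiv), i-Pr2NEt, CH2Cl2, −78 to 0 °C; then 19, −78 to 0 °C; pH 7 buffer, MeOH, H2O2
Reagents that add atoms: none
Why: Evans syn-aldol of the Z boron enolate through a Zimmerman–Traxler chair on the face away from the auxiliary benzyl group gives the (2S,3R) syn adduct, which is the threo (7''R,8''R) pair of the target; the lactone is not enolised by Bu2BOTf/amine, and the minor diastereomer from residual ent-4 is removed here.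

Step 9
Reactants: 21 (S)-4-benzyl-3-{(2S,3R)-2-[4-({(3R,4R)-4-[4-(benzyloxy)-3-methoxybenzyl]-5-oxotetrahydrofuran-3-yl}methyl)-2-methoxyphenoxy]-3-[4-(tert-butyldimethylsilyloxy)-3-methoxyphenyl]-3-hydroxypropanoyl}oxazolidin-2-one
Product: 22 (2R,3R)-2-[4-(benzyloxy)-3-methoxybenzyl]-3-[4-({(1R,2R)-1-[4-(tert-butyldimethylsilyloxy)-3-methoxyphenyl]-1,3-dihydroxypropan-2-yl}oxy)-3-methoxybenzyl]butane-1,4-diol
Conditions: LiBH4 (5 equiv), THF, H2O (1 equiv), 0 °C to rt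
Reagents that add atoms: none
Why: Reductive cleavage of the N-acyl oxazolidinone and hydride reduction of the lactone in one operation give the C9'' alcohol and the 1,4-diol without touching any stereocentre.

Step 10
Reactants: 22 (2R,3R)-2-[4-(benzyloxy)-3-methoxybenzyl]-3-[4-({(1R,2R)-1-[4-(tert-butyldimethylsilyloxy)-3-methoxyphenyl]-1,3-dihydroxypropan-2-yl}oxy)-3-methoxybenzyl]butane-1,4-diol
Product: 23 (2R,3R)-2-(4-hydroxy-3-methoxybenzyl)-3-[4-({(1R,2R)-1-[4-(tert-butyldimethylsilyloxy)-3-methoxyphenyl]-1,3-dihydroxypropan-2-yl}oxy)-3-methoxybenzyl]butane-1,4-diol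
Conditions: H2 (1 atm), 10% Pd/C, EtOAc/EtOH, rt
Reagents that add atoms: none
Why: Catalytic hydrogenolysis removes the only benzyl ether and unmasks the ring A phenol, while the silyl ether, the alkyl aryl ether and the non-phenolic benzylic alcohol are inert under neutral conditions.

Step 11
Reactants: 23 (2R,3R)-2-(4-hydroxy-3-methoxybenzyl)-3-[4-({(1R,2R)-1-[4-(tert-butyldimethylsilyloxy)-3-methoxyphenyl]-1,3-dihydroxypropan-2-yl}oxy)-3-methoxybenzyl]butane-1,4-diol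
Product: 25 (1R,2R)-1-[4-(tert-butyldimethylsilyloxy)-3-methoxyphenyl]-2-[4-({(3R,4R,5S)-5-(4-hydroxy-3-methoxyphenyl)-4-(hydroxymethyl)tetrahydrofuran-3-yl}methyl)-2-methoxyphenoxy]propane-1,3-diol, via p-quinone methide 24 (not isolated)
Conditions: DDQ (1.05 equiv), NaHCO3, CH2Cl2/1,4-dioxane, 0 °C
Reagents that add atoms: none
Why: DDQ dehydrogenation of the only free para-alkylphenol gives the ring A p-quinone methide, which is closed by 5-exo oxa-1,6-addition of the C9' hydroxyl (rings B and C are ethers and cannot form quinone methides); C7 becomes S because the aryl group settles trans to the C8 hydroxymethyl and avoids the all-cis tetrahydrofuran, and bicarbonate suppresses Friedel–Crafts closure onto ring B.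

Step 12
Reactants: 25 (1R,2R)-1-[4-(tert-butyldimethylsilyloxy)-3-methoxyphenyl]-2-[4-({(3R,4R,5S)-5-(4-hydroxy-3-methoxyphenyl)-4-(hydroxymethyl)tetrahydrofuran-3-yl}methyl)-2-methoxyphenoxy]propane-1,3-diol
Product: 26 (1R,2R)-1-(4-hydroxy-3-methoxyphenyl)-2-[4-({(3R,4R,5S)-5-(4-hydroxy-3-methoxyphenyl)-4-(hydroxymethyl)tetrahydrofuran-3-yl}methyl)-2-methoxyphenoxy]propane-1,3-diol (target)
Conditions: TBAF, AcOH (1:1), THF, 0 °C
Reagents that add atoms: none
Why: Fluoride desilylation of the ring C phenol, buffered with acetic acid so that no phenoxide can trigger retro-oxa-Michael opening at C7 or ionization at C7''.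

## Compound list

1 | diethyl malonate | CCOC(=O)CC(=O)OCC | starting material
2 | (R)-epichlorohydrin | ClC[C@H]1CO1 | starting material
3 | diethyl 2-{[(2R)-oxiran-2-yl]methyl}malonate | CCOC(=O)C(C[C@@H]1CO1)C(=O)OCC | intermediate
4 | ethyl (1S,5R)-2-oxo-3-oxabicyclo[3.1.0]hexane-1-carboxylate | O=C1OC[C@@H]2C[C@]12C(=O)OCC | intermediate
5 | 4-bromo-2-methoxyphenol | COc1cc(Br)ccc1O | starting material
6 | (4-bromo-2-methoxyphenoxy)(tert-butyl)dimethylsilane | COc1cc(Br)ccc1O[Si](C)(C)C(C)(C)C | intermediate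
7 | 4-(benzyloxy)-3-methoxybenzyl chloride | COc1cc(CCl)ccc1OCc1ccccc1 | starting material
8 | [4-(tert-butyldimethylsilyloxy)-3-methoxyphenyl]magnesium bromide | COc1cc([Mg]Br)ccc1O[Si](C)(C)C(C)(C)C | intermediate
9 | bromomagnesium enolate of ethyl (4R)-4-[4-(tert-butyldimethylsilyloxy)-3-methoxybenzyl]-2-oxotetrahydrofuran-3-carboxylate | CCOC(=O)C1=C(O[Mg]Br)OC[C@@H]1Cc1ccc(O[Si](C)(C)C(C)(C)C)c(OC)c1 | intermediate
10 | ethyl (3R,4R)-3-[4-(benzyloxy)-3-methoxybenzyl]-4-[4-(tert-butyldimethylsilyloxy)-3-methoxybenzyl]-2-oxotetrahydrofuran-3-carboxylate | O=C1OC[C@H](Cc2ccc(O[Si](C)(C)C(C)(C)C)c(OC)c2)[C@@]1(C(=O)OCC)Cc1ccc(OCc2ccccc2)c(OC)c1 | intermediate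
11 | (3R,4R)-3-[4-(benzyloxy)-3-methoxybenzyl]-4-[4-(tert-butyldimethylsilyloxy)-3-methoxybenzyl]dihydrofuran-2(3H)-one | O=C1OC[C@H](Cc2ccc(O[Si](C)(C)C(C)(C)C)c(OC)c2)[C@H]1Cc1ccc(OCc2ccccc2)c(OC)c1 | intermediate
12 | (3R,4R)-3-[4-(benzyloxy)-3-methoxybenzyl]-4-(4-hydroxy-3-methoxybenzyl)dihydrofuran-2(3H)-one | O=C1OC[C@H](Cc2ccc(O)c(OC)c2)[C@H]1Cc1ccc(OCc2ccccc2)c(OC)c1 | intermediate
13 | (S)-4-benzyloxazolidin-2-one | O=C1N[C@@H](Cc2ccccc2)CO1 | starting material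
14 | bromoacetyl bromide | BrCC(Br)=O | starting material
15 | (S)-4-benzyl-3-lithiooxazolidin-2-one | [Li]N1[C@@H](Cc2ccccc2)COC1=O | intermediate
16 | (S)-4-benzyl-3-(2-bromoacetyl)oxazolidin-2-one | O=C1OC[C@H](Cc2ccccc2)N1C(=O)CBr | intermediate
17 | (S)-4-benzyl-3-{2-[4-({(3R,4R)-4-[4-(benzyloxy)-3-methoxybenzyl]-5-oxotetrahydrofuran-3-yl}methyl)-2-methoxyphenoxy]acetyl}oxazolidin-2-one | O=C1OC[C@H](Cc2ccc(OCC(=O)N3[C@@H](Cc4ccccc4)COC3=O)c(OC)c2)[C@H]1Cc1ccc(OCc2ccccc2)c(OC)c1 | intermediate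
18 | vanillin | COc1cc(C=O)ccc1O | starting material
19 | 4-(tert-butyldimethylsilyloxy)-3-methoxybenzaldehyde | COc1cc(C=O)ccc1O[Si](C)(C)C(C)(C)C | intermediate
20 | Z-dibutylboron enolate of imide 17 | O=C1OC[C@H](Cc2ccc(O/C=C(\OB(CCCC)CCCC)N3[C@@H](Cc4ccccc4)COC3=O)c(OC)c2)[C@H]1Cc1ccc(OCc2ccccc2)c(OC)c1 | intermediate
21 | (S)-4-benzyl-3-{(2S,3R)-2-[4-({(3R,4R)-4-[4-(benzyloxy)-3-methoxybenzyl]-5-oxotetrahydrofuran-3-yl}methyl)-2-methoxyphenoxy]-3-[4-(tert-butyldimethylsilyloxy)-3-methoxyphenyl]-3-hydroxypropanoyl}oxazolidin-2-one | O=C1OC[C@H](Cc2ccc(O[C@H](C(=O)N3[C@@H](Cc4ccccc4)COC3=O)[C@H](O)c3ccc(O[Si](C)(C)C(C)(C)C)c(OC)c3)c(OC)c2)[C@H]1Cc1ccc(OCc2ccccc2)c(OC)c1 | intermediate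
22 | (2R,3R)-2-[4-(benzyloxy)-3-methoxybenzyl]-3-[4-({(1R,2R)-1-[4-(tert-butyldimethylsilyloxy)-3-methoxyphenyl]-1,3-dihydroxypropan-2-yl}oxy)-3-methoxybenzyl]butane-1,4-diol | COc1cc([C@@H](O)[C@@H](CO)Oc2ccc(C[C@@H](CO)[C@H](CO)Cc3ccc(OCc4ccccc4)c(OC)c3)cc2OC)ccc1O[Si](C)(C)C(C)(C)C | intermediate
23 | (2R,3R)-2-(4-hydroxy-3-methoxybenzyl)-3-[4-({(1R,2R)-1-[4-(tert-butyldimethylsilyloxy)-3-methoxyphenyl]-1,3-dihydroxypropan-2-yl}oxy)-3-methoxybenzyl]butane-1,4-diol | COc1cc([C@@H](O)[C@@H](CO)Oc2ccc(C[C@@H](CO)[C@H](CO)Cc3ccc(O)c(OC)c3)cc2OC)ccc1O[Si](C)(C)C(C)(C)C | intermediate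
24 | ring A p-quinone methide of 23 (ring A as 4-alkylidene-2-methoxycyclohexa-2,5-dien-1-one, C7 the exocyclic methine) | COc1cc([C@@H](O)[C@@H](CO)Oc2ccc(C[C@@H](CO)[C@H](CO)C=C3C=CC(=O)C(OC)=C3)cc2OC)ccc1O[Si](C)(C)C(C)(C)C | intermediate
25 | (1R,2R)-1-[4-(tert-butyldimethylsilyloxy)-3-methoxyphenyl]-2-[4-({(3R,4R,5S)-5-(4-hydroxy-3-methoxyphenyl)-4-(hydroxymethyl)tetrahydrofuran-3-yl}methyl)-2-methoxyphenoxy]propane-1,3-diol | COc1cc([C@@H](O)[C@@H](CO)Oc2ccc(C[C@H]3CO[C@H](c4ccc(O)c(OC)c4)[C@H]3CO)cc2OC)ccc1O[Si](C)(C)C(C)(C)C | intermediate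
26 | (1R,2R)-1-(4-hydroxy-3-methoxyphenyl)-2-[4-({(3R,4R,5S)-5-(4-hydroxy-3-methoxyphenyl)-4-(hydroxymethyl)tetrahydrofuran-3-yl}methyl)-2-methoxyphenoxy]propane-1,3-diol | COc1cc([C@@H](O)[C@@H](CO)Oc2ccc(C[C@H]3CO[C@H](c4ccc(O)c(OC)c4)[C@H]3CO)cc2OC)ccc1O | target

## Step count and risks

Total step count: 12 (steps 2, 5 and 7 are one-step reagent preparations). Longest linear sequence: 9 steps (1, 3, 4, 6, 8, 9, 10, 11, 12).

Three steps most likely to fail:

**Step 3 (one-flask cyclopropane opening and enolate benzylation).** The chelated magnesium enolate 9 may resist C-benzylation, or excess Grignard reagent may consume 7. The fallback sets out from 9 and comes back at 11. Quench 9 with aqueous NH4Cl and isolate ethyl (4R)-4-[4-(tert-butyldimethylsilyloxy)-3-methoxybenzyl]-2-oxotetrahydrofuran-3-carboxylate F1. Remove the ester first (LiCl, wet DMSO, 150 °C) to give (R)-4-[4-(tert-butyldimethylsilyloxy)-3-methoxybenzyl]dihydrofuran-2(3H)-one F2. Alkylate its lithium enolate (LiN(i-Pr)2, THF, −78 °C, then 7 and NaI). This is the classical substrate-controlled anti-alkylation of a 4-benzylbutyrolactone; it sets C8 kinetically and gives 11 directly, and the K2CO3/MeOH half of step 4 then gives 12.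

**Step 8 (boron aldol beside the butyrolactone).** Lewis-acid activation or enolisation of the lactone, or sluggish enolisation of the bulky imide, would erode yield and selectivity. The fallback sets out from 12 and comes back at 22. Reduce the lactone before the aldol (LiAlH4, THF) to (2R,3R)-2-[4-(benzyloxy)-3-methoxybenzyl]-3-(4-hydroxy-3-methoxybenzyl)butane-1,4-diol F3. Alkylate the phenol with 16 (K2CO3, MeCN) to (S)-4-benzyl-3-(2-{4-[(2R,3R)-3-[4-(benzyloxy)-3-methoxybenzyl]-4-hydroxy-2-(hydroxymethyl)butyl]-2-methoxyphenoxy}acetyl)oxazolidin-2-one F4. Run the aldol with 19 using 3.4 equiv of Bu2BOTf, so that both primary hydroxyls are carried as transient dibutylborinates, to give (S)-4-benzyl-3-{(2S,3R)-2-{4-[(2R,3R)-3-[4-(benzyloxy)-3-methoxybenzyl]-4-hydroxy-2-(hydroxymethyl)butyl]-2-methoxyphenoxy}-3-[4-(tert-butyldimethylsilyloxy)-3-methoxyphenyl]-3-hydroxypropanoyl}oxazolidin-2-one F5. LiBH4 then removes the auxiliary and gives 22.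

**Step 11 (dehydrogenative quinone methide cyclization, the key step).** Risks are over-oxidation of 25 or of the ring C carbinol, Friedel–Crafts closure onto ring B to an aryltetralin, and a kinetic cis product at C7. The fallback reaches the same benzylic electrophile by dehydration instead of dehydrogenation; it sets out from 4 and comes back at 25.
- Opening of 4 with 8/CuI, proton quench and dealkoxycarbonylation give F1 and then F2 as in the fallback to step 3.
- The lithium enolate of F2 (LiN(i-Pr)2, THF, −78 °C) adds to commercial 4-(benzyloxy)-3-methoxybenzaldehyde anti to the C4 substituent. This gives (3S,4R)-3-{[4-(benzyloxy)-3-methoxyphenyl](hydroxy)methyl}-4-[4-(tert-butyldimethylsilyloxy)-3-methoxybenzyl]dihydrofuran-2(3H)-one F6; its carbinol epimers are both usable.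
- CsF and 16 in DMF desilylate and O-alkylate in one pot to (S)-4-benzyl-3-{2-[4-({(3R,4S)-4-{[4-(benzyloxy)-3-methoxyphenyl](hydroxy)methyl}-5-oxotetrahydrofuran-3-yl}methyl)-2-methoxyphenoxy]acetyl}oxazolidin-2-one F7.
- The boron aldol with 19 (2.4 equiv Bu2BOTf, the C7 hydroxyl carried as its borinate) gives (S)-4-benzyl-3-{(2S,3R)-2-[4-({(3R,4S)-4-{[4-(benzyloxy)-3-methoxyphenyl](hydroxy)methyl}-5-oxotetrahydrofuran-3-yl}methyl)-2-methoxyphenoxy]-3-[4-(tert-butyldimethylsilyloxy)-3-methoxyphenyl]-3-hydroxypropanoyl}oxazolidin-2-one F8.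
- LiBH4 gives (2R,3R)-2-{[4-(benzyloxy)-3-methoxyphenyl](hydroxy)methyl}-3-[4-({(1R,2R)-1-[4-(tert-butyldimethylsilyloxy)-3-methoxyphenyl]-1,3-dihydroxypropan-2-yl}oxy)-3-methoxybenzyl]butane-1,4-diol F9.
- Catalytic PPTS in CH2Cl2 at 0 °C ionises the ring A carbinol to the para-benzyloxy-stabilised cation (an O-benzylated quinone methide), which the C9' hydroxyl closes 5-exo to (1R,2R)-1-[4-(tert-butyldimethylsilyloxy)-3-methoxyphenyl]-2-[4-({(3R,4R,5S)-5-[4-(benzyloxy)-3-methoxyphenyl]-4-(hydroxymethyl)tetrahydrofuran-3-yl}methyl)-2-methoxyphenoxy]propane-1,3-diol F10.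
- Hydrogenolysis (H2, Pd/C) gives 25.

## Further compounds

F1 | step 3 | ethyl (4R)-4-[4-(tert-butyldimethylsilyloxy)-3-methoxybenzyl]-2-oxotetrahydrofuran-3-carboxylate | CCOC(=O)C1C(=O)OC[C@@H]1Cc1ccc(O[Si](C)(C)C(C)(C)C)c(OC)c1
F2 | step 3 | (R)-4-[4-(tert-butyldimethylsilyloxy)-3-methoxybenzyl]dihydrofuran-2(3H)-one | O=C1C[C@@H](Cc2ccc(O[Si](C)(C)C(C)(C)C)c(OC)c2)CO1
F3 | step 8 | (2R,3R)-2-[4-(benzyloxy)-3-methoxybenzyl]-3-(4-hydroxy-3-methoxybenzyl)butane-1,4-diol | COc1cc(C[C@@H](CO)[C@H](CO)Cc2ccc(OCc3ccccc3)c(OC)c2)ccc1O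
F4 | step 8 | (S)-4-benzyl-3-(2-{4-[(2R,3R)-3-[4-(benzyloxy)-3-methoxybenzyl]-4-hydroxy-2-(hydroxymethyl)butyl]-2-methoxyphenoxy}acetyl)oxazolidin-2-one | COc1cc(C[C@@H](CO)[C@H](CO)Cc2ccc(OCc3ccccc3)c(OC)c2)ccc1OCC(=O)N1[C@@H](Cc2ccccc2)COC1=O
F5 | step 8 | (S)-4-benzyl-3-{(2S,3R)-2-{4-[(2R,3R)-3-[4-(benzyloxy)-3-methoxybenzyl]-4-hydroxy-2-(hydroxymethyl)butyl]-2-methoxyphenoxy}-3-[4-(tert-butyldimethylsilyloxy)-3-methoxyphenyl]-3-hydroxypropanoyl}oxazolidin-2-one | COc1cc(C[C@@H](CO)[C@H](CO)Cc2ccc(OCc3ccccc3)c(OC)c2)ccc1O[C@H](C(=O)N1[C@@H](Cc2ccccc2)COC1=O)[C@H](O)c1ccc(O[Si](C)(C)C(C)(C)C)c(OC)c1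
F6 | step 11 | (3S,4R)-3-{[4-(benzyloxy)-3-methoxyphenyl](hydroxy)methyl}-4-[4-(tert-butyldimethylsilyloxy)-3-methoxybenzyl]dihydrofuran-2(3H)-one | O=C1OC[C@H](Cc2ccc(O[Si](C)(C)C(C)(C)C)c(OC)c2)[C@H]1C(O)c1ccc(OCc2ccccc2)c(OC)c1
F7 | step 11 | (S)-4-benzyl-3-{2-[4-({(3R,4S)-4-{[4-(benzyloxy)-3-methoxyphenyl](hydroxy)methyl}-5-oxotetrahydrofuran-3-yl}methyl)-2-methoxyphenoxy]acetyl}oxazolidin-2-one | O=C1OC[C@H](Cc2ccc(OCC(=O)N3[C@@H](Cc4ccccc4)COC3=O)c(OC)c2)[C@H]1C(O)c1ccc(OCc2ccccc2)c(OC)c1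
F8 | step 11 | (S)-4-benzyl-3-{(2S,3R)-2-[4-({(3R,4S)-4-{[4-(benzyloxy)-3-methoxyphenyl](hydroxy)methyl}-5-oxotetrahydrofuran-3-yl}methyl)-2-methoxyphenoxy]-3-[4-(tert-butyldimethylsilyloxy)-3-methoxyphenyl]-3-hydroxypropanoyl}oxazolidin-2-one | O=C1OC[C@H](Cc2ccc(O[C@H](C(=O)N3[C@@H](Cc4ccccc4)COC3=O)[C@H](O)c3ccc(O[Si](C)(C)C(C)(C)C)c(OC)c3)c(OC)c2)[C@H]1C(O)c1ccc(OCc2ccccc2)c(OC)c1
F9 | step 11 | (2R,3R)-2-{[4-(benzyloxy)-3-methoxyphenyl](hydroxy)methyl}-3-[4-({(1R,2R)-1-[4-(tert-butyldimethylsilyloxy)-3-methoxyphenyl]-1,3-dihydroxypropan-2-yl}oxy)-3-methoxybenzyl]butane-1,4-diol | COc1cc([C@@H](O)[C@@H](CO)Oc2ccc(C[C@@H](CO)[C@H](CO)C(O)c3ccc(OCc4ccccc4)c(OC)c3)cc2OC)ccc1O[Si](C)(C)C(C)(C)C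
F10 | step 11 | (1R,2R)-1-[4-(tert-butyldimethylsilyloxy)-3-methoxyphenyl]-2-[4-({(3R,4R,5S)-5-[4-(benzyloxy)-3-methoxyphenyl]-4-(hydroxymethyl)tetrahydrofuran-3-yl}methyl)-2-methoxyphenoxy]propane-1,3-diol | COc1cc([C@@H](O)[C@@H](CO)Oc2ccc(C[C@H]3CO[C@H](c4ccc(OCc5ccccc5)c(OC)c4)[C@H]3CO)cc2OC)ccc1O[Si](C)(C)C(C)(C)C
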